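**Retrosynthetic overview**
1. The last disconnection is the ester C–O bond. It gives (R)-6-acetyl-2-(hydroxymethyl)-8-methoxy-2-methyl-2H-chromene and O-acetylferulic acid.
2. The key disconnection cuts C2–C3 and O1–C8a of the pyran ring together. It leads back to an achiral aryloxyacetone with a (Z)-2-borylvinyl group ortho to the ether oxygen. The ketone oxygen becomes O1 and the phenolic oxygen becomes the ester oxygen.
3. In the forward direction, an enantioselective rhodium-catalysed addition of C3 to the tethered ketone closes a temporary oxepine. Its tertiary alkoxide then takes over the arene by an O-to-O Smiles shift, a ring contraction from 7 to 6.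
4. Two features make this possible. The acetyl group at C6 is para to C8a of the benzene ring (ring A), which opens C8a to ipso attack. O1–C2–C1'–O is a 1,2-dioxygenated unit, so the aryl shift can pass through a five-membered spiro adduct.
5. Ring order: ring A is bought as acetovanillone and elaborated by iodination, O-alkylation with chloroacetone and Suzuki coupling with cis-1,2-diborylethene. The temporary oxepine comes next, then the pyran (ring B).

Key step: step 5

Locants: chromene numbering of the target is used throughout (O1, C2, C3, C4, C4a, C5 to C8, C8a). C1' is the exocyclic CH2 on C2.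
The enantiomer of the bisphosphine is chosen to deliver C3 to the Re face of the ketone (R at C2). The sense of induction cannot be derived from a close analogue, and both ligand antipodes are equally available.

**Route**

Step 1
Reactants: 1 acetovanillone (4'-hydroxy-3'-methoxyacetophenone)
Product: 2 5-iodoacetovanillone, 1-(4-hydroxy-3-iodo-5-methoxyphenyl)ethan-1-one
Conditions: NIS (1.05 equiv), TsOH·H2O (10 mol %), MeCN, rt
Reagents that add atoms: N-iodosuccinimide, O=C1CCC(=O)N1I
Why: In this electrophilic aromatic iodination the free phenol directs to its only open ortho position (para is blocked by the acetyl group), so iodine should enter at the carbon that becomes C4a.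

Step 2
Reactants: 2 5-iodoacetovanillone; 3 chloroacetone
Product: 4 1-(4-acetyl-2-iodo-6-methoxyphenoxy)propan-2-one
Conditions: K2CO3 (1.5 equiv), KI (10 mol %), acetone, 56 °C
Reagents that add atoms: none
Why: This is a Williamson ether synthesis (SN2, Finkelstein-assisted) on an acidic para-acyl phenol, and with iodine rather than a formyl group in the ortho position no Rap–Stoermer-type closure to a benzofuran can follow.

Step 3
Reactants: 5 acetylene; 6 bis(pinacolato)diboron
Product: 7 (Z)-1,2-bis(4,4,5,5-tetramethyl-1,3,2-dioxaborolan-2-yl)ethene
Conditions: Pt(PPh3)4 (3 mol %), DMF, 80 °C, acetylene (1 atm)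
Reagents that add atoms: none
Why: Platinum-catalysed alkyne diboration is a syn addition of the B–B bond, which fixes the Z geometry.

Step 4
Reactants: 4 1-(4-acetyl-2-iodo-6-methoxyphenoxy)propan-2-one; 7 (Z)-1,2-bis(pinacolatoboryl)ethene (2.5 equiv)
Product: 8 1-{4-acetyl-2-methoxy-6-[(Z)-2-(4,4,5,5-tetramethyl-1,3,2-dioxaborolan-2-yl)vinyl]phenoxy}propan-2-one
Conditions: PdCl2(dppf) (3 mol %), K3PO4 (2 equiv), dioxane/H2O 9:1, 50 °C
Reagents that add atoms: none
Why: Suzuki–Miyaura coupling keeps the alkene geometry, and the excess of 7 together with the lower reactivity of the remaining C–B bond (shielded by the cis aryl group) should hold the reaction at mono-coupling.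

Step 5
Reactants: 8 (Z)-alkenylboronate aryloxyacetone
Product: 10 (R)-1-[2-(hydroxymethyl)-8-methoxy-2-methyl-2H-chromen-6-yl]ethan-1-one, via (R)-benzoxepin-3-ol 9 (not isolated)
Conditions: [RhCl(C2H4)2]2 (2.5 mol %), DTBM-SEGPHOS (6 mol %) of the appropriate hand for (R)-9, KOH (0.3 equiv), H2O (3 equiv), dioxane (0.05 M), 50 °C; then, same flask, KOtBu (2.5 equiv), t-BuOH, 45 °C, dark; aq NH4Cl
Reagents that add atoms: none
Why: Proposed new method: B-to-Rh transmetalation with retention of the Z geometry gives an alkenyl complex of monovalent rhodium whose C3 inserts the tethered ketone carbonyl (C3–C2 bond, alkoxide protonated to 9), and after the base switch the tertiary alkoxide of 9 adds to C8a, the charge of the σ-adduct being held by the para acetyl group as its enolate, and the old phenolic oxygen leaves as the primary alkoxide (O1–C8a bond), an O-to-O Smiles shift that contracts the oxepine to the pyran. The closest known reaction types are the rhodium-catalysed enantioselective intramolecular 1,2-addition of aryl pinacolboronates (and of alkenylrhodium species in arylative alkynone cyclisations) to unactivated ketones, and the base-induced Smiles rearrangement of 2-(4-acetylphenoxy)-2-methylpropanamides and 2-(nitroaryloxy)ethanols through five-membered spiro adducts; new are the seven-membered closure from a preformed (Z)-alkenylboronate and the use of the aryl shift as a ring contraction. Modes of closure: the temporary oxepine closes 7-exo-trig, and the pyran closes by transannular ipso attack of oxygen on C8a (6-exo-trig, at the same time the 5-exo-trig spiro closure over O–C2–C1'–O–C8a) through an unstrained adduct of the 6,8-dioxabicyclo[3.2.1]octene type that has no bridgehead alkene. The only stereocentre, C2, is set in the carbonyl insertion by the chiral bisphosphine on rhodium (delivery of C3 to the Re face gives R) and is kept in the aryl shift, because none of the four bonds at C2 is broken. Selectivity needs: the aliphatic ketone must react and not the aryl ketone (secured by the tether, the Z alkene and the inductive activation by the α-aryloxy group), only C8a may be attacked (it alone is para to the acetyl group, the methoxy-bearing C8 is meta), and the shift must run forward and outrun epoxide formation by loss of the phenoxide (secured by the 7-to-6 contraction, the planar push-pull aryl ether of the chromene, the change from tertiary to primary alkoxide and the protic, ion-pairing medium).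

Step 6
Reactants: 10 (R)-chromenylmethanol; 11 (E)-4-acetoxy-3-methoxycinnamic acid (O-acetylferulic acid)
Product: 12 [(2R)-6-acetyl-8-methoxy-2-methyl-2H-chromen-2-yl]methyl (E)-3-(4-acetoxy-3-methoxyphenyl)acrylate
Conditions: DCC (1.3 equiv), DMAP (0.2 equiv), CH2Cl2, 0 °C to rt, dark
Reagents that add atoms: none
Why: In this Steglich esterification the primary alcohol is the only acylable group, and neither C2 nor the E alkene of the acid takes part.

Step 7
Reactants: 12 O-acetyl-protected target
Product: 13 CNP0168033.1, [(2R)-6-acetyl-8-methoxy-2-methyl-2H-chromen-2-yl]methyl (E)-3-(4-hydroxy-3-methoxyphenyl)acrylate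
Conditions: pyrrolidine (2 equiv), CH2Cl2, 0 °C to rt, dark
Reagents that add atoms: none
Why: Chemoselective aminolysis should cleave the activated aryl acetate much faster than the hindered, conjugated alkyl cinnamate, and the mild, acid-free and light-free conditions leave the chromene and C2 untouched.

**Compound list**
1 | acetovanillone | CC(=O)c1ccc(O)c(OC)c1 | starting material
2 | 5-iodoacetovanillone | CC(=O)c1cc(I)c(O)c(OC)c1 | intermediate
3 | chloroacetone | CC(=O)CCl | starting material
4 | 1-(4-acetyl-2-iodo-6-methoxyphenoxy)propan-2-one | CC(=O)COc1c(I)cc(C(C)=O)cc1OC | intermediate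
5 | acetylene | C#C | starting material
6 | bis(pinacolato)diboron | CC1(C)OB(OC1(C)C)B1OC(C)(C)C(C)(C)O1 | starting material
7 | (Z)-1,2-bis(4,4,5,5-tetramethyl-1,3,2-dioxaborolan-2-yl)ethene | CC1(C)OB(/C=C\B2OC(C)(C)C(C)(C)O2)OC1(C)C | intermediate
8 | 1-{4-acetyl-2-methoxy-6-[(Z)-2-(4,4,5,5-tetramethyl-1,3,2-dioxaborolan-2-yl)vinyl]phenoxy}propan-2-one | CC(=O)COc1c(OC)cc(C(C)=O)cc1/C=C\B1OC(C)(C)C(C)(C)O1 | intermediate
9 | (R)-1-(3-hydroxy-9-methoxy-3-methyl-2,3-dihydro-1-benzoxepin-7-yl)ethan-1-one | C[C@]1(O)COc2c(OC)cc(C(C)=O)cc2C=C1 | intermediate
10 | (R)-1-[2-(hydroxymethyl)-8-methoxy-2-methyl-2H-chromen-6-yl]ethan-1-one | OC[C@@]1(C)C=Cc2cc(C(C)=O)cc(OC)c2O1 | intermediate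
11 | (E)-4-acetoxy-3-methoxycinnamic acid | COc1cc(/C=C/C(=O)O)ccc1OC(C)=O | starting material
12 | [(2R)-6-acetyl-8-methoxy-2-methyl-2H-chromen-2-yl]methyl (E)-3-(4-acetoxy-3-methoxyphenyl)acrylate | COc1cc(/C=C/C(=O)OC[C@@]2(C)C=Cc3cc(C(C)=O)cc(OC)c3O2)ccc1OC(C)=O | intermediate
13 | CNP0168033.1, [(2R)-6-acetyl-8-methoxy-2-methyl-2H-chromen-2-yl]methyl (E)-ferulate | COc1cc(/C=C/C(=O)OC[C@@]2(C)C=Cc3cc(C(C)=O)cc(OC)c3O2)ccc1O | target

Total step count: 7
Longest linear sequence: 6 (steps 1, 2, 4, 5, 6, 7)

**Steps most likely to fail**

Step 5. Several processes could defeat this step.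
- Protodeboronation or an alkenyl-to-aryl 1,4-rhodium migration may outrun the seven-membered closure.
- Facial selectivity at the methyl ketone may be poor.
- The aryl shift may stall, or leak through loss of the phenoxide with epoxide formation.

The fallback uses known chemistry and a different bond set. It sets out from 2. Suzuki–Miyaura vinylation with potassium vinyltrifluoroborate (PdCl2(dppf), Cs2CO3, THF/H2O) would give 5-vinylacetovanillone F1. Palladium-catalysed dynamic kinetic asymmetric O-allylation of this phenol follows, with racemic 2-methyl-2-vinyloxirane. The catalyst is Pd2(dba)3·CHCl3 with the DACH-phenyl bis(2-diphenylphosphinobenzamide) ligand in the antipode that leads to the R ether, in CH2Cl2. This would give (R)-1-{4-[(1-hydroxy-2-methylbut-3-en-2-yl)oxy]-3-methoxy-5-vinylphenyl}ethan-1-one F2. Ring-closing metathesis of the two vinyl groups (second-generation Grubbs catalyst, CH2Cl2, 40 °C) comes back to the route at 10.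

Step 4. The second C–B bond may over-couple. Z-to-E isomerisation or protodeboronation may occur under the basic aqueous conditions. Intramolecular α-arylation of the tethered ketone may compete.

The fallback installs boron by trans-hydroboration of an alkyne instead of cross-coupling a diborylethene. It sets out from 4. Sonogashira coupling with trimethylsilylacetylene (PdCl2(PPh3)2, CuI, Et3N, THF) would give 1-{4-acetyl-2-methoxy-6-[(trimethylsilyl)ethynyl]phenoxy}propan-2-one F3. K2CO3 in MeOH would then give 1-(4-acetyl-2-ethynyl-6-methoxyphenoxy)propan-2-one F4. Rhodium-catalysed trans-hydroboration with pinacolborane ([RhCl(cod)]2, P(iPr)3, Et3N, cyclohexane, rt) is a formal anti addition through a vinylidene complex, and it comes back to the route at 8.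

Step 6. Acylation of the neopentyl-type alcohol may be slow. That would leave room for N-acylurea formation and for DMAP-mediated transfer of the acetyl group from the aryl acetate.

The fallback builds the cinnamate on the alcohol and needs no protecting group. It sets out from 10. Opening of Meldrum's acid (toluene, 80 °C, dark) would give the malonic half ester 3-{[(2R)-6-acetyl-8-methoxy-2-methyl-2H-chromen-2-yl]methoxy}-3-oxopropanoic acid F5. Knoevenagel–Doebner condensation with vanillin (pyridine, cat. piperidine, 40 °C) forms the E alkene with decarboxylation and comes back to the route at 13, passing by 12.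

**Further compounds**
F1 | step 5 | 1-(4-hydroxy-3-methoxy-5-vinylphenyl)ethan-1-one | C=Cc1cc(C(C)=O)cc(OC)c1O
F2 | step 5 | (R)-1-{4-[(1-hydroxy-2-methylbut-3-en-2-yl)oxy]-3-methoxy-5-vinylphenyl}ethan-1-one | OC[C@@](C)(C=C)Oc1c(C=C)cc(C(C)=O)cc1OC
F3 | step 4 | 1-{4-acetyl-2-methoxy-6-[(trimethylsilyl)ethynyl]phenoxy}propan-2-one | CC(=O)COc1c(C#C[Si](C)(C)C)cc(C(C)=O)cc1OC
F4 | step 4 | 1-(4-acetyl-2-ethynyl-6-methoxyphenoxy)propan-2-one | CC(=O)COc1c(C#C)cc(C(C)=O)cc1OC
F5 | step 6 | 3-{[(2R)-6-acetyl-8-methoxy-2-methyl-2H-chromen-2-yl]methoxy}-3-oxopropanoic acid | OC(=O)CC(=O)OC[C@@]1(C)C=Cc2cc(C(C)=O)cc(OC)c2O1
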